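**Retrosynthetic overview**
- Target ⇒ 3,3'-di-O-benzylquercetin 4',7-disulfate by hydrogenolysis of two benzyl ethers; the two S–O bonds come from SO3·pyridine acting on the free 7-OH and 4'-OH.
- That 7,4'-diol ⇒ 4',7-di-O-allyl-3,3'-di-O-benzylquercetin (Pd(0) deallylation) ⇒ 4',7-di-O-allylquercetin (benzylation of 3-OH and 3'-OH).
- 4',7-Di-O-allylquercetin ⇒ rutin: the natural 3-O-rutinoside masks 3-OH while the two most acidic phenols (7, 4') are allylated, then acid hydrolysis removes the sugar.
- No ring is formed: the A, C and B rings are bought intact in rutin.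

**Assumptions**
- The target has no stereocentre, so there is no enantiomer to control; the only stereocentres in the route are in the sugar of rutin and leave in step 2.
- Sulfate half-esters are drawn in the acid form used in the target SMILES; their salts (pyridinium, sodium, ammonium) count as the same numbered compound, and the acid form is released on H+ resin.

**Route**

Step 1
Reactants: 1 rutin (quercetin 3-O-[α-L-rhamnopyranosyl-(1→6)-β-D-glucopyranoside]); 2 allyl bromide
Product: 3 4',7-di-O-allylrutin
Conditions: allyl bromide (2.3 equiv), K2CO3 (2.5 equiv), DMF, N2, rt → 40 °C, 6 h; pour into dilute AcOH, filter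
Reagents that add atoms: allyl bromide, C=CCBr
Why: Williamson O-alkylation under carbonate control allylates only the two most acidic phenols (7-OH and 4'-OH), because 3-OH is masked by the sugar, 5-OH is hydrogen-bonded to C4=O, 3'-OH is less acidic and the sugar alcohols are not ionised.

Step 2
Reactants: 3 4',7-di-O-allylrutin
Product: 4 4',7-di-O-allylquercetin
Conditions: 2 M HCl, EtOH/H2O (1:1), 80 °C, 3 h; product precipitates on cooling
Reagents that add atoms: none
Why: Acid-catalysed glycoside (acetal) hydrolysis frees 3-OH while aryl allyl ethers are inert to hot dilute HCl, and all stereocentres leave with the sugars.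

Step 3
Reactants: 4 4',7-di-O-allylquercetin; 5 benzyl bromide
Product: 6 4',7-di-O-allyl-3,3'-di-O-benzylquercetin
Conditions: BnBr (2.4 equiv), K2CO3 (3 equiv), DMF, rt, 16 h
Reagents that add atoms: benzyl bromide, BrCc1ccccc1
Why: Williamson etherification benzylates the two remaining non-chelated hydroxyls (3-OH, 3'-OH), while the strongly hydrogen-bonded 5-OH stays free at room temperature.

Step 4
Reactants: 6 4',7-di-O-allyl-3,3'-di-O-benzylquercetin
Product: 7 3,3'-di-O-benzylquercetin (free 5-, 7- and 4'-OH)
Conditions: Pd(PPh3)4 (5 mol %), morpholine (10 equiv), THF, N2, rt, 2 h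
Reagents that add atoms: none
Why: Tsuji–Trost-type Pd(0) deallylation ionises the aryl allyl ethers to π-allyl-Pd, which excess morpholine traps, and benzyl ethers do not react with Pd(0).

Step 5
Reactants: 7 3,3'-di-O-benzylquercetin; 8 sulfur trioxide–pyridine complex
Product: 9 3,3'-di-O-benzylquercetin 4',7-bis(hydrogen sulfate)
Conditions: SO3·pyridine (6 equiv), dry pyridine, rt, 16 h; Dowex 50W (Na+ form), then Sephadex LH-20
Reagents that add atoms: sulfur trioxide–pyridine complex, O=S(=O)([O-])[n+]1ccccc1
Why: Phenol O-sulfation with an SO3–amine complex can only reach 7-OH and 4'-OH, since 3- and 3'-O are benzylated and the chelated 5-OH does not react under these mild conditions.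

Step 6
Reactants: 9 3,3'-di-O-benzylquercetin 4',7-bis(hydrogen sulfate)
Product: 10 3',5-dihydroxy-4',7-bis(sulfooxy)flavonol (quercetin 4',7-disulfate)
Conditions: H2 (1 atm), 10 % Pd/C, MeOH/H2O (4:1), rt, 3 h; filter; Dowex 50W (H+ form), 0 °C; freeze-dry
Reagents that add atoms: none
Why: Catalytic hydrogenolysis cleaves the two benzyl ethers while aryl sulfate anions and the chromone C2=C3 bond survive 1 atm H2 at room temperature, and no stereocentre exists to be set or scrambled.

**Compound list**
1 | rutin (quercetin 3-O-[α-L-rhamnopyranosyl-(1→6)-β-D-glucopyranoside]) | C[C@H]1[C@@H]([C@H]([C@H]([C@@H](O1)OC[C@@H]2[C@H]([C@@H]([C@H]([C@@H](O2)OC3=C(OC4=CC(=CC(=C4C3=O)O)O)C5=CC(=C(C=C5)O)O)O)O)O)O)O)O | starting material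
2 | allyl bromide | C=CCBr | starting material
3 | 4',7-di-O-allylrutin | C[C@H]1[C@@H]([C@H]([C@H]([C@@H](O1)OC[C@@H]2[C@H]([C@@H]([C@H]([C@@H](O2)OC3=C(OC4=CC(=CC(=C4C3=O)O)OCC=C)C5=CC(=C(C=C5)OCC=C)O)O)O)O)O)O)O | intermediate
4 | 4',7-di-O-allylquercetin | O=c1c(O)c(-c2ccc(OCC=C)c(O)c2)oc2cc(OCC=C)cc(O)c12 | intermediate
5 | benzyl bromide | BrCc1ccccc1 | starting material
6 | 4',7-di-O-allyl-3,3'-di-O-benzylquercetin | O=c1c(OCc2ccccc2)c(-c2ccc(OCC=C)c(OCc3ccccc3)c2)oc2cc(OCC=C)cc(O)c12 | intermediate
7 | 3,3'-di-O-benzylquercetin | O=c1c(OCc2ccccc2)c(-c2ccc(O)c(OCc3ccccc3)c2)oc2cc(O)cc(O)c12 | intermediate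
8 | sulfur trioxide–pyridine complex | O=S(=O)([O-])[n+]1ccccc1 | starting material
9 | 3,3'-di-O-benzylquercetin 4',7-bis(hydrogen sulfate) | O=c1c(OCc2ccccc2)c(-c2ccc(OS(=O)(=O)O)c(OCc3ccccc3)c2)oc2cc(OS(=O)(=O)O)cc(O)c12 | intermediate
10 | 3',5-dihydroxy-4',7-bis(sulfooxy)flavonol (quercetin 4',7-disulfate) | O=c1c(O)c(-c2ccc(OS(=O)(=O)O)c(O)c2)oc2cc(OS(=O)(=O)O)cc(O)c12 | target

**Step count and risks**
Total step count: 6. Longest linear sequence: 6 (fully linear from rutin).

Three steps most likely to fail:

Step 1 (regioselective bis-allylation of unprotected rutin). The risks are over-allylation at 3'-OH, incomplete reaction and polar mixtures that are hard to separate. The fallback drops protecting groups and relies on intrinsic phenol reactivity. It sets out from 1: hydrolysis with 2 M HCl in aqueous EtOH at reflux gives quercetin F1. F1 is sulfated with tetrabutylammonium hydrogen sulfate (about 3 equiv) and DCC in pyridine at 4 °C, where the hydroxyls react stepwise in order of acidity (7-OH, then 4'-OH, ahead of 3-OH; 3'-OH and the chelated 5-OH are left). The reaction is stopped at the disulfate stage by HPLC, the product is separated from 7-mono- and 3,4',7-trisulfate on Sephadex LH-20 and H+-exchanged. It comes back to the route at 10. This is shorter but gives mixtures, which is why it is not the main route.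

Step 5 (double sulfation and isolation of a very polar dianion). The risks are stalling at the monosulfate and loss on purification. The fallback uses a protected, neutral sulfate diester instead of direct SO3 sulfation. It sets out from 7: 2,2,2-trichloroethyl chlorosulfate (2.4 equiv), Et3N and DMAP in THF at 0 °C → rt give 3,3'-di-O-benzylquercetin 4',7-bis(2,2,2-trichloroethyl sulfate) F2, which can be purified on silica. Zn dust and HCO2NH4 in MeOH at rt then remove both trichloroethyl groups by reductive fragmentation. It comes back to the route at 9.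

Step 6 (hydrogenolysis in the presence of two aryl sulfates). The risks are catalyst inhibition, reduction of C2=C3 and desulfation during acid exchange. The fallback replaces benzyl by a fluoride-labile group so that no hydrogenation is needed. It sets out from 4: SEMCl and iPr2NEt in CH2Cl2 give 4',7-di-O-allyl-3,3'-bis-O-[2-(trimethylsilyl)ethoxymethyl]quercetin F3. Pd(PPh3)4/morpholine in THF gives 3,3'-bis-O-[2-(trimethylsilyl)ethoxymethyl]quercetin F4. SO3·pyridine in pyridine gives 3,3'-bis-O-[2-(trimethylsilyl)ethoxymethyl]quercetin 4',7-bis(hydrogen sulfate) F5. TBAF in THF/DMPU at 50 °C removes both SEM groups, and H+ exchange follows. It comes back to the route at 10.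

**Further compounds**
F1 | step 1 | quercetin | O=c1c(O)c(-c2ccc(O)c(O)c2)oc2cc(O)cc(O)c12
F2 | step 5 | 3,3'-di-O-benzylquercetin 4',7-bis(2,2,2-trichloroethyl sulfate) | O=c1c(OCc2ccccc2)c(-c2ccc(OS(=O)(=O)OCC(Cl)(Cl)Cl)c(OCc3ccccc3)c2)oc2cc(OS(=O)(=O)OCC(Cl)(Cl)Cl)cc(O)c12
F3 | step 6 | 4',7-di-O-allyl-3,3'-bis-O-[2-(trimethylsilyl)ethoxymethyl]quercetin | O=c1c(OCOCC[Si](C)(C)C)c(-c2ccc(OCC=C)c(OCOCC[Si](C)(C)C)c2)oc2cc(OCC=C)cc(O)c12
F4 | step 6 | 3,3'-bis-O-[2-(trimethylsilyl)ethoxymethyl]quercetin | O=c1c(OCOCC[Si](C)(C)C)c(-c2ccc(O)c(OCOCC[Si](C)(C)C)c2)oc2cc(O)cc(O)c12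
F5 | step 6 | 3,3'-bis-O-[2-(trimethylsilyl)ethoxymethyl]quercetin 4',7-bis(hydrogen sulfate) | O=c1c(OCOCC[Si](C)(C)C)c(-c2ccc(OS(=O)(=O)O)c(OCOCC[Si](C)(C)C)c2)oc2cc(OS(=O)(=O)O)cc(O)c12
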